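Start from the target: it is the only species read, so ask how many seconds of opening speed each reading is worth.

| flask | substrate | reagent | catalyst | time |
|---|---|---|---|---|
| grey | 0.0800 M | 0.120 M | 0.00160 M |  |
| teal | 0.0800 M | 0.0600 M | 0.00160 M |  |
| ochre | 0.0800 M | 0.120 M | 0.00320 M |  |
| amber | 0.0800 M | 0.120 M | 0.00160 M | 320 s |

- grey run (time / s: [target] / M): 6.4: 0.00195; 10: 0.00343; 16: 0.00521; 25: 0.00734; 40: 0.01112; 64: 0.01524; 100: 0.02043; 160: 0.02389
- teal run (time / s: [target] / M): 6.4: 8.1 × 10⁻⁴; 10: 0.00152; 16: 0.00262; 25: 0.00402; 40: 0.00568; 64: 0.00870; 100: 0.01123; 160: 0.01471
- ochre run (time / s: [target] / M): 6.4: 0.00441; 10: 0.00631; 16: 0.00966; 25: 0.01409; 40: 0.02025; 64: 0.02656; 100: 0.03213; 160: 0.03467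

(standard deviation of a reading: 2 × 10⁻⁴ M)

- Overall: substrate + reagent -> target, with catalyst as catalyst.
- Constant volume, constant temperature.
- The analysis sees a species whether free or bound.
- "The second partner" is reagent.
- An order is taken over about fifteen percent of the charge, up and down.

- the exponent of [catalyst] in the starting rate at the charge of the grey run (at the point where two percent of the substrate have become target)
- the exponent of [reagent] in the starting rate at the charge of the grey run (at the point where two percent of the substrate have become target)
- target in the amber run at 320 s, as a share of the substrate charged

Take the opening speed as the target read at 16 s over that time, a point where the scatter is 3.84 % of grey's reading: grey gives 3.26 × 10⁻⁴ M/s, teal 1.64 × 10⁻⁴ M/s and ochre 6.04 × 10⁻⁴ M/s. Teal has half the reagent of grey, and ochre has twice the catalyst of grey. Those speeds give exponents of 0.891 for catalyst and 0.992 for reagent. They span wider steps than the question's and carry the scatter, but commit to one for each.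

Now try the bench rule: target equals opening speed times time. For grey at 160 s it gives 0.0521 M, which is still inside the charge of substrate, the limiting reagent. Yet the reading is 0.459 of that figure, so the rule has stopped working.

Turn the rule round. Grey's last reading over its opening speed is 73.4 s; call this the straight-line time θ, the seconds of opening speed a reading is worth.

Then watch how fast θ grows. In grey it gains 0.443 of a second per second between 64 s and 100 s, and 0.177 between 100 s and 160 s. A straight line through those two gains reaches zero near 162 s, close to the last reading. Amber has grey's charge, so my reckoning holds θ flat and puts amber at 29.9 % of the substrate charged.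

The forecast gives exponents of 1 and 1 and, higher than my figure, 33 % for amber, within 30.5 % to 37 %, judging that “The catalyst is therefore dying”.

The flask gives exponents of 1.0 and 1.0, and amber holds 28.7 %, below my figure; its θ is 70.5 s, less than the 73.4 s read for grey.

    catalyst + substrate ⇌ catalyst-substrate complex, settled at all times (14.70 /M)
    catalyst-substrate complex + reagent → target + catalyst + by-product (3.350 /M/s)
    target + reagent → side product (0.03120 /M/s)
    target → decomposed product (0.002700 /s)

In the grey charge the catalyst-substrate complex made target with reagent while target went on to side product, in about 267 s at the charged reagent, and to decomposed product, in about 370 s. Between grey's 160 s and amber's 320 s target went from a reading of 0.02389 M to 0.0230 M, with a scatter of 2 × 10⁻⁴ M on that reading, and ochre, with the same steps at twice the catalyst, read a θ of 57.4 s at 160 s.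

The earlier runs and the new flask were generated by integration on assumed constants, noise included.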